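Substrate charged is conserved, so whatever no longer reads as free substrate has gone somewhere, and I began by asking how that reacted part divided.

| flask | substrate | partner | remark | time |
|---|---|---|---|---|
| autumn | 0.54 M | 0.69 M | run made earlier |  |
| spring | 0.54 M | 1.2 M | run made earlier |  |
| dusk | 0.54 M | 3 M | run made earlier |  |
| noon | 1.1 M | 0.648 M | run made earlier |  |
| amber | 2.0 M | 1.00 M |  | 10 h |
| green | 2.0 M | 2.50 M |  | 10 h |
| teal | 0.54 M | 0.648 M |  | 10 h |
| red | 0.54 M | 1.00 M |  | 10 h |
| violet | 0.54 M | 2.50 M |  | 10 h |
| grey | 2.0 M | 0.648 M |  | 10 h |

- autumn (time / h: target / %, substrate / %): 1.00: 24.7, 62.0; 2.00: 33.5, 48.1; 3.00: 37.9, 39.7; 4.00: 40.4, 35.7; 5.00: 41.1, 33.5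
- spring (time / h: target / %, substrate / %): 0.417: 21.3, 68.0; 0.833: 32.5, 49.4; 1.33: 41.1, 36.0; 2.50: 48.9, 23.2; 5.00: 51.5, 16.6
- dusk (time / h: target / %, substrate / %): 0.417: 40.8, 37.1; 0.833: 54.8, 16.9; 1.33: 58.9, 8.8; 2.50: 60.0, 5.6; 5.00: 58.2, 5.2
- noon (time / h: target / %, substrate / %): 1.00: 19.8, 69.9; 2.00: 25.7, 60.0; 3.00: 27.9, 56.2; 4.00: 28.8, 54.4; 5.00: 28.9, 53.4

(standard deviation of a reading: 0.3 percentage points)

- the analysis behind the earlier runs scatters by 0.3 percentage points, standard deviation
- a reading or a percentage of target counts all its forms, free or not
- a reading of substrate is of its free form alone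

- all flasks from highest to lowest amount of target, in percent of the substrate charged, at 10 h (amber / green / teal / red / violet / grey)
- the same order at 30 min (amber / green / teal / red / violet / grey)
- the amount of target, in percent of the substrate charged of the flask you put first, at 10 h
- the amount of target, in percent of the substrate charged of the flask you put last, at 10 h

In the spring run, 0.618 of the reacted substrate stood as target at 5.00 h. I called this fraction, target over substrate reacted, the share φ (the selectivity). At that same time the autumn, dusk and noon runs gave 0.618, 0.614 and 0.620.

Next I treated the flasks as level by 10 h and reckoned what that leaves free. I took partner as used one for one with substrate, with a and b the charges of substrate and partner, x the substrate reacted and K the constant of that stalled balance: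

K = x / ((a − x)(b − x))

The last dusk reading gave K = 7.33 /M.

Then I turned the question round: what would put green above violet? My reckoning gave:

violet: reacted 93.6%, target 57.8%

green: reacted 85.3%, target 52.7%

grey: target 18.2%

So, with violet held at φ, green would need a share of 0.677, a step wider than the difference between the noon and dusk shares at 5.00 h. I put violet first and grey last. But the highest target reading so far was 0.324 M, in the dusk run, while my green stood higher, at 1.05 M, so φ had not been tried there.

The forecast gave violet > green > red > teal > amber > grey at 10 h and violet > green > red > amber > teal > grey at 30 min, with 54% (51% to 57%) for its first flask and 17% (15% to 19%) for its last. It held that “a parallel unseen product forms, independent of concentrations”. Its first and last flasks were mine, though its top lay lower than my 57.8%.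

The flasks gave green > violet > red > teal > amber > grey at 10 h and violet > green > red > amber > teal > grey at 30 min, with 67.5% at the top and 17.9% at the bottom.

    substrate + partner ⇌ target (K = 4.11 /M, k = 1.60 × 10⁻⁴ /M/s)
    substrate + partner ⇌ isomer of the product (K = 3.40 /M, k = 8.39 × 10⁻⁵ /M/s)
    crystals ⇌ target, rate k3*(cs3 - [target]) while solid is left; crystals form when [target] > cs3 (solubility = 0.330 M, k = 0.00764 /s)

At 10 h green held crystals equal to 51.0% of its substrate, counted within its target, with 0.331 M of target dissolved. Its share came to 0.733, past the 0.677 the turned-round question required.

Take a neighbour of grey charged with 1.2 M of substrate. K gives 44.8% of that substrate reacted, so 55.2% free, and φ then gives 27.7% of target. The computed flask held 55% of its substrate free and 26.4% of target at 10 h, with crystals at 0%.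

(The earlier runs and the new flask were computed from invented constants; scatter was added.)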